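## Structural features

The target is a cis-fused decalin of the eremophilane type: ring A (C1–C5, C10) carries the C2 ketone and the C4 methyl (C15), ring B (C5–C10) carries the C7 isopropenyl group and acyloxy groups at C8 ((R)-2-methylbutanoate) and C9 (tiglate), and the rings share the quaternary C5 (methyl C14) and C10–H. Six ring stereocentres are contiguous along C4–C5–C10–C9–C8–C7: C14, C15, H10 and the isopropenyl group lie on one face (β), the two ester oxygens on the other (α), and a seventh centre sits in the 2-methylbutanoyl group. In the favoured chair–chair form the isopropenyl group, the C8 oxygen and C15 are equatorial, while the C9 oxygen is axial and syn to the C4–C5 bond, that is, on the concave face. The fragile elements are the two different esters on a cis-diol (acyl migration), the tiglate (a Michael acceptor), the isopropenyl group (it rules out hydrogenation and late electrophilic oxidation, and slips into conjugation whenever C8 is a ketone), and C10–H, which can epimerise whenever C9 is a ketone. The real difficulties are the quaternary C5 between two stereocentres, C15 cis to C14, and an axial C9 oxygen on the hindered face next to a differently acylated C8 oxygen. The key step exploits the cis C5(Me)/C10(H) junction lying between C4 and the C8 oxygen: a ring A 2-methylcyclohex-2-enone with its carbonyl at C4 is a dienophile across C5=C10, and a 1-methoxy-3-silyloxydiene supplies C6–C9 with oxygen at C8.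

## Logic of the disconnections

31 to 29: the C4–C15 bond is cut. C15 is β to the C2 ketone, so it is the product of a methyl conjugate addition to 29. Hydrogenation of a C4 methylene is avoided: it cannot be run beside the isopropenyl and tiglate groups, and on the accessible convex face it would deliver hydrogen where carbon is needed. The forward step must bring methyl in from the β face and leave the tiglate alone.

29 to 26 (through 28 and 27): the C3=C4 bond and the C2 carbonyl are traced to a C2 silyl ether and a C4 acetate. C2 stays masked through every hydride step, and the former dienophile carbonyl at C4 becomes the leaving group that creates the enone. The forward steps need a desilylation, an oxidation and an E1cB elimination that two esters tolerate.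

26 to 25: the acyl–O9 bond is cut. The tiglate goes on last in ring B so that no hydride or enolate step meets it. The demand is acylation of an axial, flanked hydroxyl without migration of the neighbouring C8 ester.

25 to 22 (through 24 and 23): the C9–H bond is cut. An axial α oxygen at C9 cannot be delivered directly to the concave face, but a C9 ketone (24) is reduced from the open β face to exactly this alcohol. The ketone comes from the equatorial 9β epimer 23, which convex-face enolate oxidation gives naturally. The forward steps must not epimerise C10 or C8 and must not let the C8 ester migrate.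

22 to 20 and 21: the acyl–O8 bond is cut. With O9 still silylated the two oxygens are never equivalent, so each ester is placed unambiguously. The esterification must keep the α-centre of 21.

20 to 17 (through 19 and 18): the C8–H, C7–H and C6–H bonds are cut. Axial hydride addition gives the equatorial C8 alcohol, and conjugate reduction followed by equilibration gives the equatorial isopropenyl group. This requires a conformationally anchored ring B and a C7 epimerisation that does not move the alkene into conjugation.

17 to 15 (through 16): the C7–C11 bond and then the C7–I bond are cut. The enone fixes C7 as the only α-vinylic position, so the isopropenyl group is introduced by α-iodination and cross-coupling under neutral conditions.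

15 to 13 (through 14): the C9–O bond is cut. The enone can enolise only toward C9 because C5 is quaternary, so the silyl dienol ether 14 forms as a single regioisomer. Its oxidation must take place on the C8=C9 bond only.

13 to 11 (through 12): the O–Si and O–acetyl bonds are cut. Silylating the unhindered C2 hydroxyl and acetylating the neopentyl C4 hydroxyl differentiates the two oxygens. With both on the β face they act as a conformational anchor: they are diequatorial only in the chair–chair form that places C4 axial on ring B.

11 to 9 (through 10): the C4–H bond is cut. The free C2 hydroxyl of 9 directs a chelation-controlled reduction of the C4 ketone to the cis-1,3-diol, which ordinary convex-face hydride attack would not give. The saturated, chelated carbonyl must react ahead of the enone.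

9 to 6 and 7 (through 8): the C5–C6 and C9–C10 bonds are cut, which opens ring B and removes C5 and C10 as stereocentres. The precursors are the chiral enone 6 and diene 7. The silyl group of 6 is chosen to be acid-labile so that the directing hydroxyl of 9 is freed in the same work-up. The forward step needs anti facial selectivity with respect to the C2 oxygen and normal diene/enone regiochemistry.

6 to 1 (through 5, 4, 3 and 2): the O–Si bond, the acetate and finally the ring C–O bond are traced back to the isopropenyl C–C bond of 1. This puts the controlling stereocentre into the chiral pool. The forward rearrangement must keep its configuration and must not trigger β-elimination.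

## Other disconnections considered

Alternative 1: The cut is C3–C4 and C5–C10 (ring A). A trienyl tiglate A1, with a 2-silyloxydiene on C10–C1–C2–C3 and the tiglate on O9, would close by an intramolecular Diels–Alder reaction to the γ-lactone A2.
- In its favour: the (E)-tiglate is the dienophile, so the cis relation of C14 and C15 follows stereospecifically from alkene geometry. On this point it is better than the chosen plan, which spends separate steps on C15. It would set C4, C5 and C10 in one step, against two centres in the chosen key step, and the silyl enol ether is a direct precursor of the C2 ketone.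
- Against it here: an α,β-dimethylacrylate is a poor dienophile and must form a quaternary centre. The ester tether has to adopt its disfavoured s-cis form to reach a five-membered lactone. Facial control rests only on the C9 centre. The tiglate carbonyl becomes C6, so ring B must still be closed at C6–C7, C6 deoxygenated, and a new tiglate put on O9.
- Comparison: structurally it is more ambitious; mechanistically it is less secure (a high-temperature cycloaddition of an unactivated, tethered ester); in step economy it is at best equal, because the steps saved on C15 are spent on ring B.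

Alternative 2: The cut is C5–C6 (ring B). In the methylenecyclohexane A3, hydrogen-atom transfer from Fe(acac)3/PhSiH3 to the C5 methylene would give a tertiary C5 radical that adds to C6 of the tethered α-methylene ketone, forming A4.
- In its favour: the quaternary centre is made under mild, neutral conditions. C15 is already in place and the C8/C9 oxygens arrive with their final configuration, so no inversion at C9 is needed; on both points it is better than the chosen plan.
- Against it here: the cis-diol emerges as an acetonide, so the two oxygens still have to be told apart, which the chosen plan never needs to do. Cis fusion and the C5 configuration depend on the face of radical attack, and C7 on a protonation. The isopropenyl group requires late methylenation of an acetyl group whose α-carbon is epimerisable and has a β-oxygen. A3 carries four stereocentres that must be assembled first.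
- Comparison: the ring closure itself is on a par with the chosen key step in reliability, but it builds one bond and one ring atom array rather than two bonds. The overall count is unlikely to be lower.

Alternative 3: The cut is C9–C10 (ring B). Cathodic reduction of the enone aldehyde A5 would join the β-carbon C10 of the ring A enone to the C9 aldehyde and give the hydroxy ketone A6.
- In its favour: the C2 ketone, C15, C14, the isopropenyl group and the C8 oxygen are all in place. The product has a free C9 hydroxyl next to a silylated C8 oxygen, so the two esters could be placed without redox inversion or ring A protecting groups. In endgame economy it is better than the chosen plan.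
- Against it here: the closure must set C10 (cis fusion) and C9 (axial hydroxyl syn to C4) together, and neither outcome is assured for a radical-anion cyclisation. A5 needs the quaternary C5 next to C4 and an acyclic C7/C8 pair made enantioselectively without a ring to relay stereochemistry, and its α-silyloxy aldehyde is epimerisable.
- Comparison: structurally it defers the hardest centre to an unsolved acyclic problem; mechanistically its stereochemical outcome is less predictable than a suprafacial cycloaddition; in step economy it is equal or better after the key step and worse before it.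

Key step: step 4

Remarks on assumptions:
- Atoms are numbered as in the target (ring A C1–C5 and C10, ring B C5–C10, C14 on C5, C15 on C4). β denotes the face carrying C14; α the opposite face. "Decalin" names use this numbering. TBS = tert-butyldimethylsilyl, TES = triethylsilyl.
- C6 of adduct 8 is formed as an epimer mixture and is not assigned; it is lost in the same step.
- (S)-Carvone, diene 7, (R)-2-methylbutanoic acid, tigloyl chloride and tributyl(prop-1-en-2-yl)stannane are taken as commercial.

## Route

Step 1
Reactants: 1 (S)-carvone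
Product: 4 (S)-5-acetoxy-2-methylcyclohex-2-en-1-one, via methoxy hydroperoxide 2 (not isolated), via peracetate 3 (not isolated)
Conditions: O3, CH2Cl2/MeOH, −78 °C; then Ac2O, Et3N, DMAP (cat.), 0 °C → rt
Reagents that add atoms: ozone, [O-][O+]=O; methanol, CO
Why: Ozone cleaves the electron-rich isopropenyl alkene ahead of the enone and methanol traps the carbonyl oxide as 2; acetylation to 3 triggers a Criegee rearrangement in which the ring carbon migrates to oxygen with retention, so the (S) centre of 1 becomes the (S) acetate.

Step 2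
Reactants: 4 (S)-5-acetoxy-2-methylcyclohex-2-en-1-one
Product: 5 (S)-5-hydroxy-2-methylcyclohex-2-en-1-one
Conditions: K2CO3 (cat.), MeOH, 0 °C
Reagents that add atoms: none
Why: Carbonate-catalysed transesterification frees the alcohol; low temperature and a weak base are chosen so that methanolysis outruns β-elimination of the β-acyloxy ketone.

Step 3
Reactants: 5 (S)-5-hydroxy-2-methylcyclohex-2-en-1-one
Product: 6 (S)-2-methyl-5-(triethylsilyloxy)cyclohex-2-en-1-one
Conditions: TESCl, imidazole, DMF, 0 °C
Reagents that add atoms: chlorotriethylsilane, CC[Si](Cl)(CC)CC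
Why: Routine silylation; the triethylsilyl ether is bulky enough to direct the cycloaddition and to survive the Lewis acid, yet it is cleaved in the acidic work-up of step 4.

Step 4
Reactants: 6 (S)-2-methyl-5-(triethylsilyloxy)cyclohex-2-en-1-one; 7 (E)-1-methoxy-3-(trimethylsilyloxy)buta-1,3-diene
Product: 9 2β-hydroxy-5β-methyl-10βH-decal-6-ene-4,8-dione, via cis-fused silyl enol ether adduct 8 (not isolated)
Conditions: EtAlCl2 (0.5 equiv), toluene, −30 → 0 °C; then 1 M HCl, THF, rt
Reagents that add atoms: none
Why: This is a Lewis acid-promoted Diels–Alder reaction, a concerted but asynchronous [4+2] cycloaddition whose stepwise Mukaiyama–Michael/ring-closure variant converges on the same adduct; the closest known reaction type is the EtAlCl2-promoted addition of 2-silyloxydienes to carvone-type 2-methylcyclohex-2-enones. Coordination of the C4 carbonyl activates C5=C10, and the nucleophilic CH2 terminus of 7 bonds to the β-carbon C10 while the methoxy-bearing carbon bonds to the α-carbon C5, so the diene oxygen ends at C8. Ring B is closed by the cycloaddition itself: C5–C6 and C9–C10 form suprafacially on one face of the alkene, so the ring fusion is necessarily cis. The two new stereocentres, C5 and C10, are controlled by the C2 silyloxy group, because the diene bonds to the face of the half-chair anti to it, as is usual for 5-substituted cyclohexenones, which places C14 and H10 on the β face. The selectivity required is facial and regiochemical; the first is secured by the C2 substituent and the second by the matched polarity of diene and enone. Aqueous acid then hydrolyses the silyl enol ether of 8, eliminates methanol across C6–C7 to give the enone, and removes the triethylsilyl group to free the C2 hydroxyl needed in step 5.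

Step 5
Reactants: 9 2β-hydroxy-5β-methyl-10βH-decal-6-ene-4,8-dione
Product: 11 2β,4β-dihydroxy-5β-methyl-10βH-decal-6-en-8-one, via diethylborinate chelate 10 (not isolated)
Conditions: Et2BOMe, THF/MeOH, −78 °C; NaBH4; AcOH, then MeOH co-evaporation
Reagents that add atoms: none
Why: Narasaka–Prasad reduction: the boron bridge between O2 and the C4 carbonyl holds the C2 oxygen axial and covers the β face of C4, so external hydride adds from the α face and gives the cis-1,3-diol (4β-OH); the chelated saturated ketone is far more electrophilic than the enone carbonyl.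

Step 6
Reactants: 11 2β,4β-dihydroxy-5β-methyl-10βH-decal-6-en-8-one
Product: 12 2β-(TBS-oxy)-4β-hydroxy-5β-methyl-10βH-decal-6-en-8-one
Conditions: TBSCl (1.05 equiv), imidazole, DMF, 0 °C
Reagents that add atoms: tert-butylchlorodimethylsilane, CC(C)(C)[Si](C)(C)Cl
Why: The C2 hydroxyl lies between two methylene groups whereas the C4 hydroxyl is neopentyl (next to quaternary C5), so silylation should be site-selective.

Step 7
Reactants: 12 2β-(TBS-oxy)-4β-hydroxy-5β-methyl-10βH-decal-6-en-8-one
Product: 13 4β-acetoxy-2β-(TBS-oxy)-5β-methyl-10βH-decal-6-en-8-one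
Conditions: Ac2O, DMAP, pyridine, 40 °C
Reagents that add atoms: acetic anhydride, CC(=O)OC(C)=O
Why: DMAP-catalysed acetylation installs the leaving group for step 19; with the C2 and C4 oxygens both β the decalin is held in the chair–chair form with C4 axial on ring B, since the other form would make them 1,3-diaxial, and this anchor underlies the stereocontrol of steps 8, 11, 12 and 16.

Step 8
Reactants: 13 4β-acetoxy-2β-(TBS-oxy)-5β-methyl-10βH-decal-6-en-8-one
Product: 15 4β-acetoxy-2β-(TBS-oxy)-5β-methyl-9β-(TES-oxy)-10βH-decal-6-en-8-one, via silyl dienol ether 14 (not isolated)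
Conditions: TESOTf, Et3N, CH2Cl2, −78 → 0 °C; then mCPBA, NaHCO3, CH2Cl2/hexane, −20 °C
Reagents that add atoms: triethylsilyl trifluoromethanesulfonate, CC[Si](CC)(CC)OS(=O)(=O)C(F)(F)F; 3-chloroperbenzoic acid, OOC(=O)c1cccc(Cl)c1
Why: Soft enolisation can only occur toward C9 (C5 has no hydrogen) and gives 14; Rubottom oxidation then epoxidises the electron-rich C8=C9 bond from the convex β face, anti to the pseudoaxial C4, and silyl migration gives the α'-silyloxy enone, whose C9 configuration is temporary.

Step 9
Reactants: 15 4β-acetoxy-2β-(TBS-oxy)-5β-methyl-9β-(TES-oxy)-10βH-decal-6-en-8-one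
Product: 16 4β-acetoxy-2β-(TBS-oxy)-7-iodo-5β-methyl-9β-(TES-oxy)-10βH-decal-6-en-8-one
Conditions: I2, pyridine, CH2Cl2, rt
Reagents that add atoms: iodine, II
Why: Johnson α-iodination of an enone (conjugate addition of pyridine, iodination of the enolate, elimination), a sequence that works on 4,4-disubstituted cyclohexenones and touches neither ester nor silyl ether.

Step 10
Reactants: 16 4β-acetoxy-2β-(TBS-oxy)-7-iodo-5β-methyl-9β-(TES-oxy)-10βH-decal-6-en-8-one
Product: 17 4β-acetoxy-2β-(TBS-oxy)-5β-methyl-7-(prop-1-en-2-yl)-9β-(TES-oxy)-10βH-decal-6-en-8-one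
Conditions: tributyl(prop-1-en-2-yl)stannane, PdCl2(PhCN)2 (cat.), AsPh3, CuI, NMP, rt
Reagents that add atoms: tributyl(prop-1-en-2-yl)stannane, C=C(C)[Sn](CCCC)(CCCC)CCCC
Why: Stille coupling of an α-iodoenone under neutral conditions forms the C7–C11 bond without exposing the base-sensitive α'-silyloxy enone and acetate to aqueous base.

Step 11
Reactants: 17 4β-acetoxy-2β-(TBS-oxy)-5β-methyl-7-(prop-1-en-2-yl)-9β-(TES-oxy)-10βH-decal-6-en-8-one
Product: 19 4β-acetoxy-2β-(TBS-oxy)-5β-methyl-7β-(prop-1-en-2-yl)-9β-(TES-oxy)-10βH-decalin-8-one, via lithium enolate 18 (not isolated)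
Conditions: LiBH(s-Bu)3, THF, −78 °C; AcOH, −78 °C; then DBU (cat.), CH2Cl2, 0 °C
Reagents that add atoms: none
Why: The hindered borohydride reduces α-substituted, β-unsubstituted enones in the 1,4 sense (as with carvone); α-protonation of the extended enolate keeps the alkene out of conjugation, and brief base equilibration places the isopropenyl group equatorial (7β), the only arrangement in the anchored ring B that avoids a 1,3-diaxial clash with C4.

Step 12
Reactants: 19 4β-acetoxy-2β-(TBS-oxy)-5β-methyl-7β-(prop-1-en-2-yl)-9β-(TES-oxy)-10βH-decalin-8-one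
Product: 20 4β-acetoxy-2β-(TBS-oxy)-5β-methyl-7β-(prop-1-en-2-yl)-9β-(TES-oxy)-10βH-decalin-8α-ol
Conditions: NaBH4, CeCl3·7H2O, MeOH, −40 °C
Reagents that add atoms: none
Why: A small hydride adds axially from the unhindered β face of a cyclohexanone flanked by two equatorial substituents and should give the equatorial 8α alcohol, trans to the isopropenyl group; the near-neutral Luche conditions suppress C7 epimerisation and silyl migration.

Step 13
Reactants: 20 4β-acetoxy-2β-(TBS-oxy)-5β-methyl-7β-(prop-1-en-2-yl)-9β-(TES-oxy)-10βH-decalin-8α-ol; 21 (R)-2-methylbutanoic acid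
Product: 22 4β-acetoxy-2β-(TBS-oxy)-5β-methyl-8α-[(2R)-2-methylbutanoyloxy]-7β-(prop-1-en-2-yl)-9β-(TES-oxy)-10βH-decalin
Conditions: EDC·HCl, DMAP, CH2Cl2, 0 °C → rt
Reagents that add atoms: none
Why: Steglich esterification of an equatorial secondary alcohol; carbodiimide activation avoids a ketene, so the α-stereocentre of 21 is kept, and O9 is still silylated, so only O8 can be acylated.

Step 14
Reactants: 22 4β-acetoxy-2β-(TBS-oxy)-5β-methyl-8α-[(2R)-2-methylbutanoyloxy]-7β-(prop-1-en-2-yl)-9β-(TES-oxy)-10βH-decalin
Product: 23 4β-acetoxy-2β-(TBS-oxy)-5β-methyl-8α-[(2R)-2-methylbutanoyloxy]-7β-(prop-1-en-2-yl)-10βH-decalin-9β-ol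
Conditions: HF·pyridine, pyridine, THF, 0 °C
Reagents that add atoms: none
Why: Buffered fluoride cleaves the secondary triethylsilyl ether well before the TBS ether and leaves the esters alone; the weakly acidic medium disfavours acyl migration.

Step 15
Reactants: 23 4β-acetoxy-2β-(TBS-oxy)-5β-methyl-8α-[(2R)-2-methylbutanoyloxy]-7β-(prop-1-en-2-yl)-10βH-decalin-9β-ol
Product: 24 4β-acetoxy-2β-(TBS-oxy)-5β-methyl-8α-[(2R)-2-methylbutanoyloxy]-7β-(prop-1-en-2-yl)-10βH-decalin-9-one
Conditions: Dess–Martin periodinane, NaHCO3, CH2Cl2, rt
Reagents that add atoms: none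
Why: Dess–Martin oxidation under buffered, essentially neutral conditions gives the α-acyloxy ketone without enolisation, so C10 (cis fusion) and C8 are not epimerised.

Step 16
Reactants: 24 4β-acetoxy-2β-(TBS-oxy)-5β-methyl-8α-[(2R)-2-methylbutanoyloxy]-7β-(prop-1-en-2-yl)-10βH-decalin-9-one
Product: 25 4β-acetoxy-2β-(TBS-oxy)-5β-methyl-8α-[(2R)-2-methylbutanoyloxy]-7β-(prop-1-en-2-yl)-10βH-decalin-9α-ol
Conditions: LiBH(s-Bu)3, THF, −78 °C; AcOH quench at −78 °C
Reagents that add atoms: none
Why: The axial trajectory on the α face is blocked by the syn-axial C4, so the bulky hydride attacks equatorially from the β face and gives the axial 9α alcohol, cis to the C8 ester; with steps 14 and 15 this inverts C9, and the cold acidic quench keeps the C8 ester from migrating.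

Step 17
Reactants: 25 4β-acetoxy-2β-(TBS-oxy)-5β-methyl-8α-[(2R)-2-methylbutanoyloxy]-7β-(prop-1-en-2-yl)-10βH-decalin-9α-ol
Product: 26 4β-acetoxy-2β-(TBS-oxy)-5β-methyl-8α-[(2R)-2-methylbutanoyloxy]-7β-(prop-1-en-2-yl)-9α-tigloyloxy-10βH-decalin
Conditions: tigloyl chloride, DMAP, pyridine, 50 °C
Reagents that add atoms: (E)-2-methylbut-2-enoyl chloride, C/C=C(\C)C(Cl)=O
Why: DMAP-catalysed acylation with the acid chloride; the (E)-alkene of the tiglate is the stable isomer and tolerates forcing conditions, and migration of the C8 ester to the axial C9 position would be uphill.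

Step 18
Reactants: 26 4β-acetoxy-2β-(TBS-oxy)-5β-methyl-8α-[(2R)-2-methylbutanoyloxy]-7β-(prop-1-en-2-yl)-9α-tigloyloxy-10βH-decalin
Product: 27 4β-acetoxy-5β-methyl-8α-[(2R)-2-methylbutanoyloxy]-7β-(prop-1-en-2-yl)-9α-tigloyloxy-10βH-decalin-2β-ol
Conditions: HF·pyridine, THF, rt
Reagents that add atoms: none
Why: Fluoride desilylation under mildly acidic conditions leaves all three esters and the isopropenyl group untouched.

Step 19
Reactants: 27 4β-acetoxy-5β-methyl-8α-[(2R)-2-methylbutanoyloxy]-7β-(prop-1-en-2-yl)-9α-tigloyloxy-10βH-decalin-2β-ol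
Product: 29 5β-methyl-8α-[(2R)-2-methylbutanoyloxy]-7β-(prop-1-en-2-yl)-9α-tigloyloxy-10βH-decal-3-en-2-one, via β-acetoxy ketone 28 (not isolated)
Conditions: Dess–Martin periodinane, NaHCO3, CH2Cl2, rt; then DBU, rt
Reagents that add atoms: none
Why: Oxidation gives the β-acetoxy ketone 28 and DBU expels acetate by E1cB across C3–C4; C5 is quaternary, so the enone has no γ-hydrogen and cannot deconjugate, and no stereocentre in the molecule is α to the new carbonyl.

Step 20
Reactants: 29 5β-methyl-8α-[(2R)-2-methylbutanoyloxy]-7β-(prop-1-en-2-yl)-9α-tigloyloxy-10βH-decal-3-en-2-one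
Product: 31 target CNP0312791.1 (4β,5β-dimethyl-8α-[(2R)-2-methylbutanoyloxy]-7β-(prop-1-en-2-yl)-9α-tigloyloxy-10βH-decalin-2-one), via lithium enolate 30 (not isolated)
Conditions: Me2CuLi, Et2O, −78 → −30 °C; aq NH4Cl
Reagents that add atoms: lithium dimethylcuprate, [Li+].C[Cu-]C
Why: Gilman conjugate addition to a 4,4-disubstituted cyclohexenone; the enone is far more reactive than the α,β-disubstituted tiglate or the saturated esters at low temperature, and methyl enters C4 from the convex β face because the α face is covered by C9 and its tigloyloxy group, which sets C15 cis to C14.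

## Compound list

1 | (S)-carvone | CC1=CC[C@H](C(C)=C)CC1=O | starting material
2 | (5S)-5-(1-hydroperoxy-1-methoxyethyl)-2-methylcyclohex-2-en-1-one | CC1=CC[C@H](C(C)(OC)OO)CC1=O | intermediate
3 | (5S)-5-(1-acetylperoxy-1-methoxyethyl)-2-methylcyclohex-2-en-1-one | CC1=CC[C@H](C(C)(OC)OOC(C)=O)CC1=O | intermediate
4 | (S)-5-acetoxy-2-methylcyclohex-2-en-1-one | CC1=CC[C@H](OC(C)=O)CC1=O | intermediate
5 | (S)-5-hydroxy-2-methylcyclohex-2-en-1-one | CC1=CC[C@H](O)CC1=O | intermediate
6 | (S)-2-methyl-5-(triethylsilyloxy)cyclohex-2-en-1-one | CC1=CC[C@H](O[Si](CC)(CC)CC)CC1=O | intermediate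
7 | (E)-1-methoxy-3-(trimethylsilyloxy)buta-1,3-diene | CO/C=C/C(=C)O[Si](C)(C)C | starting material
8 | 6-methoxy-5β-methyl-2β-(TES-oxy)-8-(trimethylsilyloxy)-10βH-decal-7-en-4-one (C6 epimers) | C1(O[Si](C)(C)C)=CC(OC)[C@@]2(C)[C@H](C[C@H](O[Si](CC)(CC)CC)CC2=O)C1 | intermediate
9 | 2β-hydroxy-5β-methyl-10βH-decal-6-ene-4,8-dione | C1=C[C@@]2(C)[C@H](C[C@H](O)CC2=O)CC1=O | intermediate
10 | 2-O-diethylboryl derivative of 9 | C1=C[C@@]2(C)[C@H](C[C@H](OB(CC)CC)CC2=O)CC1=O | intermediate
11 | 2β,4β-dihydroxy-5β-methyl-10βH-decal-6-en-8-one | C1=C[C@@]2(C)[C@H](C[C@H](O)C[C@@H]2O)CC1=O | intermediate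
12 | 2β-(TBS-oxy)-4β-hydroxy-5β-methyl-10βH-decal-6-en-8-one | C1=C[C@@]2(C)[C@H](C[C@H](O[Si](C)(C)C(C)(C)C)C[C@@H]2O)CC1=O | intermediate
13 | 4β-acetoxy-2β-(TBS-oxy)-5β-methyl-10βH-decal-6-en-8-one | C1=C[C@@]2(C)[C@H](C[C@H](O[Si](C)(C)C(C)(C)C)C[C@@H]2OC(C)=O)CC1=O | intermediate
14 | 4β-acetoxy-2β-(TBS-oxy)-5β-methyl-8-(TES-oxy)-10βH-decala-6,8-diene | C1=C[C@@]2(C)[C@H](C[C@H](O[Si](C)(C)C(C)(C)C)C[C@@H]2OC(C)=O)C=C1O[Si](CC)(CC)CC | intermediate
15 | 4β-acetoxy-2β-(TBS-oxy)-5β-methyl-9β-(TES-oxy)-10βH-decal-6-en-8-one | C1=C[C@@]2(C)[C@H](C[C@H](O[Si](C)(C)C(C)(C)C)C[C@@H]2OC(C)=O)[C@@H](O[Si](CC)(CC)CC)C1=O | intermediate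
16 | 4β-acetoxy-2β-(TBS-oxy)-7-iodo-5β-methyl-9β-(TES-oxy)-10βH-decal-6-en-8-one | IC1=C[C@@]2(C)[C@H](C[C@H](O[Si](C)(C)C(C)(C)C)C[C@@H]2OC(C)=O)[C@@H](O[Si](CC)(CC)CC)C1=O | intermediate
17 | 4β-acetoxy-2β-(TBS-oxy)-5β-methyl-7-(prop-1-en-2-yl)-9β-(TES-oxy)-10βH-decal-6-en-8-one | C=C(C)C1=C[C@@]2(C)[C@H](C[C@H](O[Si](C)(C)C(C)(C)C)C[C@@H]2OC(C)=O)[C@@H](O[Si](CC)(CC)CC)C1=O | intermediate
18 | lithium 7(8)-enolate of 19 | C=C(C)C=1C[C@@]2(C)[C@H](C[C@H](O[Si](C)(C)C(C)(C)C)C[C@@H]2OC(C)=O)[C@@H](O[Si](CC)(CC)CC)C=1[O-].[Li+] | intermediate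
19 | 4β-acetoxy-2β-(TBS-oxy)-5β-methyl-7β-(prop-1-en-2-yl)-9β-(TES-oxy)-10βH-decalin-8-one | C=C(C)[C@H]1C[C@@]2(C)[C@H](C[C@H](O[Si](C)(C)C(C)(C)C)C[C@@H]2OC(C)=O)[C@@H](O[Si](CC)(CC)CC)C1=O | intermediate
20 | 4β-acetoxy-2β-(TBS-oxy)-5β-methyl-7β-(prop-1-en-2-yl)-9β-(TES-oxy)-10βH-decalin-8α-ol | C=C(C)[C@H]1C[C@@]2(C)[C@H](C[C@H](O[Si](C)(C)C(C)(C)C)C[C@@H]2OC(C)=O)[C@@H](O[Si](CC)(CC)CC)[C@@H]1O | intermediate
21 | (R)-2-methylbutanoic acid | CC[C@@H](C)C(=O)O | starting material
22 | 8α-(2R)-2-methylbutanoate of 20 | C=C(C)[C@H]1C[C@@]2(C)[C@H](C[C@H](O[Si](C)(C)C(C)(C)C)C[C@@H]2OC(C)=O)[C@@H](O[Si](CC)(CC)CC)[C@@H]1OC(=O)[C@H](C)CC | intermediate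
23 | 4β-acetoxy-2β-(TBS-oxy)-5β-methyl-8α-[(2R)-2-methylbutanoyloxy]-7β-(prop-1-en-2-yl)-10βH-decalin-9β-ol | C=C(C)[C@H]1C[C@@]2(C)[C@H](C[C@H](O[Si](C)(C)C(C)(C)C)C[C@@H]2OC(C)=O)[C@@H](O)[C@@H]1OC(=O)[C@H](C)CC | intermediate
24 | 4β-acetoxy-2β-(TBS-oxy)-5β-methyl-8α-[(2R)-2-methylbutanoyloxy]-7β-(prop-1-en-2-yl)-10βH-decalin-9-one | C=C(C)[C@H]1C[C@@]2(C)[C@H](C[C@H](O[Si](C)(C)C(C)(C)C)C[C@@H]2OC(C)=O)C(=O)[C@@H]1OC(=O)[C@H](C)CC | intermediate
25 | 4β-acetoxy-2β-(TBS-oxy)-5β-methyl-8α-[(2R)-2-methylbutanoyloxy]-7β-(prop-1-en-2-yl)-10βH-decalin-9α-ol | C=C(C)[C@H]1C[C@@]2(C)[C@H](C[C@H](O[Si](C)(C)C(C)(C)C)C[C@@H]2OC(C)=O)[C@H](O)[C@@H]1OC(=O)[C@H](C)CC | intermediate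
26 | 9α-tiglate of 25 | C=C(C)[C@H]1C[C@@]2(C)[C@H](C[C@H](O[Si](C)(C)C(C)(C)C)C[C@@H]2OC(C)=O)[C@H](OC(=O)/C(C)=C/C)[C@@H]1OC(=O)[C@H](C)CC | intermediate
27 | 4β-acetoxy-5β-methyl-8α-[(2R)-2-methylbutanoyloxy]-7β-(prop-1-en-2-yl)-9α-tigloyloxy-10βH-decalin-2β-ol | C=C(C)[C@H]1C[C@@]2(C)[C@H](C[C@H](O)C[C@@H]2OC(C)=O)[C@H](OC(=O)/C(C)=C/C)[C@@H]1OC(=O)[C@H](C)CC | intermediate
28 | 4β-acetoxy-5β-methyl-8α-[(2R)-2-methylbutanoyloxy]-7β-(prop-1-en-2-yl)-9α-tigloyloxy-10βH-decalin-2-one | C=C(C)[C@H]1C[C@@]2(C)[C@H](CC(=O)C[C@@H]2OC(C)=O)[C@H](OC(=O)/C(C)=C/C)[C@@H]1OC(=O)[C@H](C)CC | intermediate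
29 | 5β-methyl-8α-[(2R)-2-methylbutanoyloxy]-7β-(prop-1-en-2-yl)-9α-tigloyloxy-10βH-decal-3-en-2-one | C=C(C)[C@H]1C[C@@]2(C)[C@H](CC(=O)C=C2)[C@H](OC(=O)/C(C)=C/C)[C@@H]1OC(=O)[C@H](C)CC | intermediate
30 | lithium 2(3)-enolate of 31 | C=C(C)[C@H]1C[C@@]2(C)[C@H](CC([O-])=C[C@@H]2C)[C@H](OC(=O)/C(C)=C/C)[C@@H]1OC(=O)[C@H](C)CC.[Li+] | intermediate
31 | CNP0312791.1: 4β,5β-dimethyl-8α-[(2R)-2-methylbutanoyloxy]-7β-(prop-1-en-2-yl)-9α-tigloyloxy-10βH-decalin-2-one | C=C(C)[C@H]1C[C@@]2(C)[C@H](CC(=O)C[C@@H]2C)[C@H](OC(=O)/C(C)=C/C)[C@@H]1OC(=O)[C@H](C)CC | target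

## Step count and least certain steps

Total: 20 steps. Longest linear sequence: 20 steps (1 to 31); 7 and 21 enter as purchased materials.

Step 4 (key step). The most likely failure is a sluggish cycloaddition at the α-methyl enone, which must form a quaternary centre. That would leave time for Lewis-acid decomposition of the diene, for interception at the Mukaiyama–Michael stage, or for acid-induced β-elimination of the C2 silyloxy group with aromatisation of the dienophile. The fallback makes the two bonds one after the other, setting out from 6 and 7. A TiCl4-promoted Mukaiyama–Michael addition at −78 °C, again anti to the silyloxy group, should give the vinylogous ester Michael adduct F1. A base such as DBU should then close ring B by intramolecular Michael addition of the C5 enolate to C6 with loss of methoxide, giving the silylated enedione F2; the tether enforces the cis fusion. Acidic desilylation (1 M HCl, THF) returns to the route at 9.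

Step 5. Facial selectivity may be poor if reduction escapes the chelate, since convex-face attack would give the 4α alcohol and remove the conformational anchor; some 1,2-reduction of the enone is also possible. The fallback replaces chelate control by catalyst control, setting out from 9. Silylation of the C2 hydroxyl (TBSCl, imidazole) gives the silyl ether F3. Its C4 carbonyl, flanked by a large quaternary and a small methylene group, is then reduced with a 2-methyl-CBS-oxazaborolidine and catecholborane, the catalyst enantiomer being chosen to deliver hydride to the α face. This returns directly to 12.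

Step 11. Three processes may interfere: 1,2- instead of 1,4-hydride addition at the hindered β-carbon, incomplete equilibration at C7, and migration of the isopropenyl double bond into conjugation with the C8 ketone during that equilibration. The fallback avoids an α-isopropenyl ketone altogether, setting out from 15. Conjugate reduction with LiBH(s-Bu)3 gives the lithium enolate F4, which is trapped with acetone from the convex face to give the 7β-(2-hydroxypropan-2-yl) ketone F5. Reduction with NaBH4/CeCl3 gives the diol F6. Esterification of its secondary C8 hydroxyl with 21 (EDC, DMAP) gives the hydroxy ester F7. Syn-dehydration of the tertiary alcohol with Burgess reagent, which should favour the less substituted alkene, returns to the route at 22.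

Step 17. The axial C9 hydroxyl, flanked by the ring fusion and the C8 ester, may acylate slowly, and under forcing basic conditions the C8 acyl group could migrate first. The fallback builds the tiglate in two stages, setting out from 25. Esterification with the more reactive saturated acid 2-(diethoxyphosphoryl)propanoic acid (DCC, DMAP) gives the phosphonate ester F8. A Horner–Wadsworth–Emmons reaction with acetaldehyde (LiCl, DBU, MeCN) then forms the (E)-alkene and returns to 26.

Step 20. Addition at the neopentyl C4 may be slow because both faces are encumbered, and prolonged exposure could let the cuprate attack the tiglate or erode facial selectivity. The fallback delivers the carbon as a methylene, setting out from 29. Corey–Chaykovsky cyclopropanation (Me3S(O)I, NaH, DMSO) from the convex β face gives the cyclopropyl ketone F9. Reductive opening with SmI2 (THF, t-BuOH) cleaves the external cyclopropane bond that overlaps with the carbonyl and leaves the 4β-methyl group, returning to the route at 31.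

## Further compounds

F1 | step 4 | (3R,5S)-3-[(E)-4-methoxy-2-oxobut-3-enyl]-2-methyl-5-(triethylsilyloxy)cyclohexan-1-one (C2 epimers; target C10 and C2 centres as shown) | CO/C=C/C(=O)C[C@H]1C[C@H](O[Si](CC)(CC)CC)CC(=O)C1C
F2 | step 4 | 5β-methyl-2β-(TES-oxy)-10βH-decal-6-ene-4,8-dione | C1=C[C@@]2(C)[C@H](C[C@H](O[Si](CC)(CC)CC)CC2=O)CC1=O
F3 | step 5 | 2β-(TBS-oxy)-5β-methyl-10βH-decal-6-ene-4,8-dione | C1=C[C@@]2(C)[C@H](C[C@H](O[Si](C)(C)C(C)(C)C)CC2=O)CC1=O
F4 | step 11 | lithium 7(8)-enolate from conjugate reduction of 15 | C=1C[C@@]2(C)[C@H](C[C@H](O[Si](C)(C)C(C)(C)C)C[C@@H]2OC(C)=O)[C@@H](O[Si](CC)(CC)CC)C=1[O-].[Li+]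
F5 | step 11 | 4β-acetoxy-2β-(TBS-oxy)-7β-(2-hydroxypropan-2-yl)-5β-methyl-9β-(TES-oxy)-10βH-decalin-8-one | CC(C)(O)[C@H]1C[C@@]2(C)[C@H](C[C@H](O[Si](C)(C)C(C)(C)C)C[C@@H]2OC(C)=O)[C@@H](O[Si](CC)(CC)CC)C1=O
F6 | step 11 | 4β-acetoxy-2β-(TBS-oxy)-7β-(2-hydroxypropan-2-yl)-5β-methyl-9β-(TES-oxy)-10βH-decalin-8α-ol | CC(C)(O)[C@H]1C[C@@]2(C)[C@H](C[C@H](O[Si](C)(C)C(C)(C)C)C[C@@H]2OC(C)=O)[C@@H](O[Si](CC)(CC)CC)[C@@H]1O
F7 | step 11 | 8α-(2R)-2-methylbutanoate of F6 | CC(C)(O)[C@H]1C[C@@]2(C)[C@H](C[C@H](O[Si](C)(C)C(C)(C)C)C[C@@H]2OC(C)=O)[C@@H](O[Si](CC)(CC)CC)[C@@H]1OC(=O)[C@H](C)CC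
F8 | step 17 | 9α-[2-(diethoxyphosphoryl)propanoyl] ester of 25 | C=C(C)[C@H]1C[C@@]2(C)[C@H](C[C@H](O[Si](C)(C)C(C)(C)C)C[C@@H]2OC(C)=O)[C@H](OC(=O)C(C)P(=O)(OCC)OCC)[C@@H]1OC(=O)[C@H](C)CC
F9 | step 20 | 3β,4β-methano (cyclopropyl) ketone from 29 | C=C(C)[C@H]1C[C@@]2(C)[C@H](CC(=O)[C@@H]3C[C@@H]32)[C@H](OC(=O)/C(C)=C/C)[C@@H]1OC(=O)[C@H](C)CC
A1 | alternative 1 | trienyl tiglate: 2-silyloxydiene with the tiglate on O9 | C=C(O[Si](C)(C)C(C)(C)C)/C=C/[C@H](OC(=O)/C(C)=C/C)[C@@H](CC1(C)OCCO1)O[Si](C)(C)C(C)(C)C
A2 | alternative 1 | cis-fused ring A γ-lactone from the intramolecular Diels–Alder reaction | O=C1[C@@]2(C)[C@H](C=C(O[Si](C)(C)C(C)(C)C)C[C@@H]2C)[C@H](O1)[C@@H](CC3(C)OCCO3)O[Si](C)(C)C(C)(C)C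
A3 | alternative 2 | 5-methylenecyclohexane with tethered α-methylene ketone | C=C1[C@@H](C)CC2(OCCO2)C[C@@H]1[C@@H]3OC(C)(C)O[C@@H]3C(=C)C(C)=O
A4 | alternative 2 | cis-decalin with C7 acetyl, C8/C9 acetonide and C2 ketal | CC(=O)[C@H]1C[C@@]2(C)[C@H](CC3(OCCO3)C[C@@H]2C)[C@H](OC4(C)C)[C@@H]1O4
A5 | alternative 3 | ring A enone with tethered C9 aldehyde | C=C(C)[C@@H](C[C@@]1(C)C=CC(=O)C[C@@H]1C)[C@H](C=O)O[Si](C)(C)C(C)(C)C
A6 | alternative 3 | cis-decalin with C9 hydroxyl, C8 silyl ether and C7 isopropenyl | C=C(C)[C@H]1C[C@@]2(C)[C@H](CC(=O)C[C@@H]2C)[C@H](O)[C@@H]1O[Si](C)(C)C(C)(C)C
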